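**Retrosynthetic overview**
- Fusarilin A ⇐ its N-Cbz benzyl ester, by one hydrogenolysis that removes both benzyl groups.
- C2–O bond ⇐ anti opening of a cyclopentane-fused N-Cbz aziridine at its secondary carbon by octanoic acid (puts the octanoyloxy group trans to N).
- C3–Ph bond ⇐ exo-face phenyl addition to the aziridino ketone (tertiary OH ends cis to N).
- Two C–N bonds (key step) ⇐ catalytic asymmetric aziridination of benzyl 3-oxocyclopent-1-ene-1-carboxylate (sets the quaternary amino acid carbon and the absolute configuration).
- Rings: the cyclopentane is bought intact; the aziridine is the only ring made (step 3) and it is opened again in step 5.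

Assumption: the quinine-derived amine is taken to give the (1S,5S)-aziridine on this new substrate (the quinidine-derived pseudo-enantiomer is used if the sense is opposite), and 3-oxocyclopent-1-ene-1-carboxylic acid is bought.

**Step 1**
Reactants: 1 3-oxocyclopent-1-ene-1-carboxylic acid; 2 benzyl bromide
Product: 4 benzyl 3-oxocyclopent-1-ene-1-carboxylate, via potassium 3-oxocyclopent-1-ene-1-carboxylate 3 (not isolated)
Conditions: BnBr (1.1 equiv), K2CO3 (1.1 equiv), DMF, 23 °C
Reagents that add atoms: benzyl bromide (2), BrCc1ccccc1
Why: Carboxylate O-alkylation (SN2) by benzyl bromide is mild enough to leave the enone untouched and installs an ester that is later removed by hydrogenolysis; no stereocentre is formed.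

**Step 2**
Reactants: 5 benzyl N-hydroxycarbamate; 6 p-toluenesulfonyl chloride
Product: 7 benzyl N-(tosyloxy)carbamate
Conditions: TsCl (1.0 equiv), Et3N (1.05 equiv), Et2O, 0 °C
Reagents that add atoms: p-toluenesulfonyl chloride (6), Cc1ccc(cc1)S(Cl)(=O)=O
Why: O-Sulfonylation of the N-hydroxycarbamate (sulfonyl transfer to the more nucleophilic oxygen) gives the bench-stable N–O aziridinating reagent; no stereocentre is formed.

**Step 3**
Reactants: 4 benzyl 3-oxocyclopent-1-ene-1-carboxylate; 7 benzyl N-(tosyloxy)carbamate
Product: 8 dibenzyl (1S,5S)-4-oxo-6-azabicyclo[3.1.0]hexane-1,6-dicarboxylate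
Conditions: 9-amino(9-deoxy)epi-quinine (20 mol%), N-Boc-D-phenylglycine (30 mol%), NaHCO3 (2 equiv), CHCl3, 25 °C
Reagents that add atoms: benzyl N-(tosyloxy)carbamate (7), O=C(NOS(=O)(=O)c1ccc(C)cc1)OCc1ccccc1
Why: Proposed new method: iminium–enamine aziridination by a cinchona primary amine, extended to a β-alkoxycarbonyl cyclopentenone so that the aza-Michael step creates a tetrasubstituted α-amino ester centre — the amine condenses with the ketone of 4 to a catalyst-bound iminium ion whose β-carbon is made more electrophilic by the ester, the carbamate nitrogen of 7 (held by the protonated quinuclidine) adds to one enantioface of that carbon and fixes 1S, and the catalyst-bound enamine carbon then displaces tosylate from nitrogen in a 3-exo-tet closure that can only give the cis-fused aziridine (5S); the closest known reaction type is the amine-catalysed asymmetric aziridination of unsubstituted cyclic and acyclic enones with N-(tosyloxy)carbamates (aza-Michael-initiated ring closure).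

**Step 4**
Reactants: 8 dibenzyl (1S,5S)-4-oxo-6-azabicyclo[3.1.0]hexane-1,6-dicarboxylate; 9 phenylmagnesium bromide
Product: 11 dibenzyl (1S,4S,5S)-4-hydroxy-4-phenyl-6-azabicyclo[3.1.0]hexane-1,6-dicarboxylate, via bromomagnesium tertiary alkoxide 10 (not isolated)
Conditions: PhMgBr (1.3 equiv), LaCl3·2LiCl (0.3 equiv), THF, −78 °C; AcOH quench at −78 °C
Reagents that add atoms: phenylmagnesium bromide (9), Br[Mg]c1ccccc1
Why: Lanthanide-promoted Grignard 1,2-addition is much faster at the ketone than at the hindered benzyl ester or the carbamate and suppresses enolisation, and phenyl enters the bicyclo[3.1.0] ketone from the exo face anti to the aziridine, which places the new hydroxyl cis to nitrogen (4S).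

**Step 5**
Reactants: 11 dibenzyl (1S,4S,5S)-4-hydroxy-4-phenyl-6-azabicyclo[3.1.0]hexane-1,6-dicarboxylate; 12 octanoic acid
Product: 13 benzyl (1S,2R,3S)-1-{[(benzyloxy)carbonyl]amino}-3-hydroxy-2-(octanoyloxy)-3-phenylcyclopentane-1-carboxylate
Conditions: n-C7H15CO2H (5 equiv), i-Pr2NEt (1.5 equiv), DMF, 70 °C
Reagents that add atoms: octanoic acid (12), CCCCCCCC(=O)O
Why: Nucleophilic ring opening of an N-alkoxycarbonyl-activated aziridine-2-carboxylate by a carboxylate is an SN2 attack at the secondary carbon (the quaternary α-ester carbon is blocked) with inversion, so the octanoyloxy group ends trans to nitrogen (2R) while the acidic buffer keeps the tertiary alcohol from attacking the carbamate.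

**Step 6**
Reactants: 13 benzyl (1S,2R,3S)-1-{[(benzyloxy)carbonyl]amino}-3-hydroxy-2-(octanoyloxy)-3-phenylcyclopentane-1-carboxylate
Product: 15 Fusarilin A, (1S,2R,3S)-1-amino-3-hydroxy-2-(octanoyloxy)-3-phenylcyclopentane-1-carboxylic acid, via N-carboxy amino acid 14 (not isolated)
Conditions: H2 (1 atm), 10% Pd/C, EtOAc–MeOH, 23 °C
Reagents that add atoms: none
Why: Catalytic hydrogenolysis cleaves the benzyl ester and the benzyl carbamate (the carbamic acid loses CO2) under neutral conditions that spare the octanoate and the tertiary benzylic alcohol, and the trans amino ester cannot undergo O-to-N acyl shift, so all three stereocentres are retained.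

**Compound list**
1 | 3-oxocyclopent-1-ene-1-carboxylic acid | O=C1C=C(C(=O)O)CC1 | starting material
2 | benzyl bromide | BrCc1ccccc1 | starting material
3 | potassium 3-oxocyclopent-1-ene-1-carboxylate | O=C1C=C(C(=O)[O-])CC1.[K+] | intermediate
4 | benzyl 3-oxocyclopent-1-ene-1-carboxylate | O=C1C=C(C(=O)OCc2ccccc2)CC1 | intermediate
5 | benzyl N-hydroxycarbamate | O=C(NO)OCc1ccccc1 | starting material
6 | p-toluenesulfonyl chloride | Cc1ccc(cc1)S(Cl)(=O)=O | starting material
7 | benzyl N-(tosyloxy)carbamate | O=C(NOS(=O)(=O)c1ccc(C)cc1)OCc1ccccc1 | intermediate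
8 | dibenzyl (1S,5S)-4-oxo-6-azabicyclo[3.1.0]hexane-1,6-dicarboxylate (aziridine cis-fused; N on the face opposite the C1 ester) | O=C(OCc1ccccc1)N1[C@H]2[C@]1(C(=O)OCc1ccccc1)CCC2=O | intermediate
9 | phenylmagnesium bromide | Br[Mg]c1ccccc1 | starting material
10 | bromomagnesium (1S,4S,5S)-1,6-bis(benzyloxycarbonyl)-4-phenyl-6-azabicyclo[3.1.0]hexan-4-olate | O=C(OCc1ccccc1)N1[C@H]2[C@]1(C(=O)OCc1ccccc1)CC[C@]2(O[Mg]Br)c1ccccc1 | intermediate
11 | dibenzyl (1S,4S,5S)-4-hydroxy-4-phenyl-6-azabicyclo[3.1.0]hexane-1,6-dicarboxylate (OH cis to the aziridine N, phenyl trans) | O=C(OCc1ccccc1)N1[C@H]2[C@]1(C(=O)OCc1ccccc1)CC[C@]2(O)c1ccccc1 | intermediate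
12 | octanoic acid | CCCCCCCC(=O)O | starting material
13 | benzyl (1S,2R,3S)-1-{[(benzyloxy)carbonyl]amino}-3-hydroxy-2-(octanoyloxy)-3-phenylcyclopentane-1-carboxylate | CCCCCCCC(=O)O[C@@H]1[C@](NC(=O)OCc2ccccc2)(C(=O)OCc2ccccc2)CC[C@]1(O)c1ccccc1 | intermediate
14 | (1S,2R,3S)-1-(carboxyamino)-3-hydroxy-2-(octanoyloxy)-3-phenylcyclopentane-1-carboxylic acid | CCCCCCCC(=O)O[C@@H]1[C@](NC(=O)O)(C(=O)O)CC[C@]1(O)c1ccccc1 | intermediate
15 | Fusarilin A, (1S,2R,3S)-1-amino-3-hydroxy-2-(octanoyloxy)-3-phenylcyclopentane-1-carboxylic acid | CCCCCCCC(=O)O[C@@H]1[C@](N)(C(=O)O)CC[C@]1(O)c1ccccc1 | target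

**Step count**
Total steps: 6. Longest linear sequence: 5 (steps 1, 3, 4, 5, 6); step 2 is a one-step side branch to the reagent.

**Three steps most likely to fail**

Step 3 (the new aziridination). The risks are slow iminium formation or aza-Michael addition at the fully substituted β-carbon, and an uncatalysed background reaction of this doubly activated alkene that erodes the enantiomeric excess. The fallback uses known chemistry, sets out from 4 and comes back at 8. Compound 4 is aziridinated with 7 under plain base mediation (K2CO3, CH2Cl2, 23 °C), the established uncatalysed aza-Michael-initiated ring closure of enones with N-(sulfonyloxy)carbamates, which gives racemic material. The enantiomers are separated by preparative chromatography on a chiral stationary phase; 8 goes on, and dibenzyl (1R,5R)-4-oxo-6-azabicyclo[3.1.0]hexane-1,6-dicarboxylate F1 is set aside.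

Step 4 (phenyl addition). The risks are attack of the organometallic or of the new alkoxide on the activated N-Cbz group, base-induced opening of the keto aziridine, and insufficient facial bias. The fallback reverses the order of C–C and C–N bond formation; it sets out from 4 and comes back at 11. The ketone of 4 is phenylated by catalytic asymmetric aryl transfer (Ph2Zn, Ti(OiPr)4, chiral bis(sulfonamide) diol ligand, toluene) to benzyl (R)-3-hydroxy-3-phenylcyclopent-1-ene-1-carboxylate F2. Its enoate is then aziridinated with 7 and K2CO3: the carbamate anion adds to the β-carbon on the hydroxyl face (hydrogen bond, anti to phenyl) and the ester enolate closes onto nitrogen, giving 11 with no organometallic step on the aziridine. Enantiomeric purity then rests on the aryl-transfer catalyst, which is unproven on this enone, and is upgraded by crystallising 11.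

Step 5 (aziridine opening). The secondary carbon is flanked by two fully substituted carbons, and the carboxylate must approach from the face that carries the phenyl and ester groups, so the SN2 opening may be very slow. The fallback moves deprotection ahead of C–O bond formation; it sets out from 11 and comes back at 15. Compound 11 is hydrogenolysed briefly (H2, Pd/C, MeOH), which passes through (1S,4S,5S)-4-hydroxy-4-phenyl-6-azabicyclo[3.1.0]hexane-1,6-dicarboxylic acid F3; this loses CO2 to give the free N–H aziridine amino acid (1S,4S,5S)-4-hydroxy-4-phenyl-6-azabicyclo[3.1.0]hexane-1-carboxylic acid F4. This zwitterion is heated in neat octanoic acid (60–70 °C). The N-protonated aziridinium carries no N-substituent and is far more electrophilic than the carbamate, and it is opened at the secondary carbon with inversion to give 15 directly.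

**Further compounds**
F1 | step 3 | dibenzyl (1R,5R)-4-oxo-6-azabicyclo[3.1.0]hexane-1,6-dicarboxylate | O=C(OCc1ccccc1)N1[C@@H]2[C@@]1(C(=O)OCc1ccccc1)CCC2=O
F2 | step 4 | benzyl (R)-3-hydroxy-3-phenylcyclopent-1-ene-1-carboxylate | O=C(OCc1ccccc1)C1=C[C@@](O)(c2ccccc2)CC1
F3 | step 5 | (1S,4S,5S)-4-hydroxy-4-phenyl-6-azabicyclo[3.1.0]hexane-1,6-dicarboxylic acid | OC(=O)N1[C@H]2[C@]1(C(=O)O)CC[C@]2(O)c1ccccc1
F4 | step 5 | (1S,4S,5S)-4-hydroxy-4-phenyl-6-azabicyclo[3.1.0]hexane-1-carboxylic acid | N1[C@H]2[C@]1(C(=O)O)CC[C@]2(O)c1ccccc1
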